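**Strategy**

Everything rests on cutting the methylene bridge between the CH2 on C5 of the dihydrobenzofuran ring (flanked by the C4 and C6 phenols) and C3 of the 4-hydroxy-2-pyranone ring. The key step copies the presumed biosynthesis: a C5 dimethylaminomethyl (Mannich) precursor expels dimethylamine to give an ortho-quinone methide, which C3 of 6-ethyl-4-hydroxy-5-methyl-2-pyranone, the nucleophilic carbon between the C2 lactone carbonyl and the C4 enol, captures by conjugate addition. This joins the two complete, unprotected halves in one operation. The precursor already carries both stereocentres: the acyl one from (S)-2-methylbutanoic acid, the furan one from a Pd-catalysed asymmetric allylic etherification.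

Key step: step 10

Assumption: the (S,S) hand of the DACH-phenyl Trost ligand is taken to deliver the (2S)-dihydrofuran in step 6; if a pilot run shows the opposite sense, the enantiomeric ligand is used and nothing else changes.

Remark: the acylphloroglucinols and the pyranone are drawn as their phenol/enol tautomers throughout.

**Route**

Step 1
Reactants: 1 2-methyl-2-vinyloxirane (racemic)
Product: 2 (2E)-4-chloro-2-methylbut-2-en-1-ol
Conditions: TiCl4, CH2Cl2, −80 °C; aq. work-up
Reagents that add atoms: titanium tetrachloride, Cl[Ti](Cl)(Cl)Cl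
Why: Lewis-acid activation of the vinyl epoxide and SN2′ delivery of chloride to the vinyl terminus should give the E-configured 1,4-chlorohydrin (known conjugate opening of isoprene monoxide).

Step 2
Reactants: 2 (2E)-4-chloro-2-methylbut-2-en-1-ol
Product: 3 (2E)-4-chloro-2-methylbut-2-en-1-yl methyl carbonate
Conditions: ClCO2Me, pyridine, CH2Cl2, 0 °C
Reagents that add atoms: methyl chloroformate, COC(=O)Cl
Why: Standard O-acylation of a primary alcohol with a chloroformate installs the leaving group for the later Pd step and leaves the allylic chloride untouched.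

Step 3
Reactants: 4 (2S)-2-methylbutanoic acid; 5 phloroglucinol (benzene-1,3,5-triol)
Product: 7 (2S)-2-methyl-1-(2,4,6-trihydroxyphenyl)butan-1-one, via (2S)-2-methylbutanoyl chloride 6 (not isolated)
Conditions: (COCl)2, cat. DMF, CH2Cl2, 0 °C → rt; then 5, AlCl3 (3.5 equiv), PhNO2/CH2Cl2, 0 °C → rt; aq. HCl
Reagents that add atoms: none
Why: Friedel–Crafts C-acylation of phloroglucinol is self-limiting at the mono-ketone (the acyl group deactivates the ring), and keeping the temperature low should suppress ketene formation and so preserve the chiral-pool (S) α-centre.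

Step 4
Reactants: 7 (2S)-2-methyl-1-(2,4,6-trihydroxyphenyl)butan-1-one; 3 (2E)-4-chloro-2-methylbut-2-en-1-yl methyl carbonate
Product: 8 methyl (2E)-2-methyl-4-{2,4,6-trihydroxy-3-[(2S)-2-methylbutanoyl]phenyl}but-2-en-1-yl carbonate
Conditions: 7 (1.5 equiv), DBU (1.0 equiv), NaI (cat.), THF, 0 °C → rt
Reagents that add atoms: none
Why: C-alkylation of the acylphloroglucinol (a vinylogous acid, soft at ring carbon) by SN2 at the primary allylic chloride follows the known amidine-mediated C-prenylation of acylphloroglucinols, with excess 7 limiting double alkylation and the E geometry carried over unchanged.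

Step 5
Reactants: 8 methyl (2E)-2-methyl-4-{2,4,6-trihydroxy-3-[(2S)-2-methylbutanoyl]phenyl}but-2-en-1-yl carbonate
Product: 9 methyl (2E)-4-{6-[(tert-butyldimethylsilyl)oxy]-2,4-dihydroxy-3-[(2S)-2-methylbutanoyl]phenyl}-2-methylbut-2-en-1-yl carbonate (silyl ether on the OH para to the acyl group)
Conditions: TBSCl (1.05 equiv), imidazole (2 equiv), CH2Cl2/DMF, −20 → 0 °C
Reagents that add atoms: tert-butyldimethylsilyl chloride, CC(C)(C)[Si](C)(C)Cl
Why: The OH para to the ketone is the most acidic and the only one not engaged in the hydrogen bond to the carbonyl, so one equivalent of silyl chloride should cap it selectively, blocking the one oxygen that could otherwise compete in the ring closure.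

Step 6
Reactants: 9 methyl (2E)-4-{6-[(tert-butyldimethylsilyl)oxy]-2,4-dihydroxy-3-[(2S)-2-methylbutanoyl]phenyl}-2-methylbut-2-en-1-yl carbonate
Product: 11 (2S)-1-[(2S)-4,6-dihydroxy-2-(prop-1-en-2-yl)-2,3-dihydro-1-benzofuran-7-yl]-2-methylbutan-1-one, via 4-O-TBS dihydrobenzofuran 10 (not isolated)
Conditions: Pd2(dba)3·CHCl3 (2.5 mol %), (S,S)-DACH-phenyl Trost ligand (7.5 mol %), AcOH (1 equiv), CH2Cl2, rt; then TBAF (1.1 equiv), THF, 0 °C
Reagents that add atoms: none
Why: Pd(0) ionises the allylic carbonate to a π-allyl complex that the only free OH ortho to the side chain closes 5-exo at the internal terminus (Trost asymmetric allylic etherification, known for o-(4-carbonyloxy-3-methylbut-2-enyl)phenols), the C2 configuration being set by the chiral ligand acting on π-allyl faces that interconvert through the unsubstituted CH2 terminus, and buffered fluoride then cleaves the aryl silyl ether in the same flask.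

Step 7
Reactants: 11 (2S)-1-[(2S)-4,6-dihydroxy-2-(prop-1-en-2-yl)-2,3-dihydro-1-benzofuran-7-yl]-2-methylbutan-1-one
Product: 12 (2S)-1-[(2S)-5-[(dimethylamino)methyl]-4,6-dihydroxy-2-(prop-1-en-2-yl)-2,3-dihydro-1-benzofuran-7-yl]-2-methylbutan-1-one
Conditions: Me2N+=CH2 I− (1.1 equiv), Et3N (1.1 equiv), CH2Cl2, 0 °C → rt
Reagents that add atoms: Eschenmoser's salt (N,N-dimethylmethyleneiminium iodide), C[N+](C)=C.[I-]
Why: Mannich aminomethylation with the preformed iminium salt should occur at C5, the only unsubstituted ring carbon and the one activated by two ortho hydroxyls and the para ring oxygen.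

Step 8
Reactants: 13 methyl 3-oxopentanoate; 14 N-methoxy-N-methylpropanamide
Product: 15 methyl 4-methyl-3,5-dioxoheptanoate
Conditions: 13 (2 equiv), NaH, THF, 0 °C; n-BuLi, 0 °C; then 14, −78 → 0 °C; aq. HCl
Reagents that add atoms: none
Why: The γ-carbanion of the β-keto ester dianion (Huckin–Weiler) is acylated by the Weinreb amide, whose chelated tetrahedral intermediate prevents over-addition.

Step 9
Reactants: 15 methyl 4-methyl-3,5-dioxoheptanoate
Product: 16 6-ethyl-4-hydroxy-5-methyl-2H-pyran-2-one
Conditions: DBU (1.5 equiv), toluene, reflux; aq. HCl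
Reagents that add atoms: none
Why: Base-mediated enolisation of the C5 ketone and lactonisation of its enol oxygen onto the ester with loss of methanol is the standard closure of 3,5-dioxo esters to 4-hydroxy-2-pyranones.

Step 10
Reactants: 12 (2S)-1-[(2S)-5-[(dimethylamino)methyl]-4,6-dihydroxy-2-(prop-1-en-2-yl)-2,3-dihydro-1-benzofuran-7-yl]-2-methylbutan-1-one; 16 6-ethyl-4-hydroxy-5-methyl-2H-pyran-2-one
Product: 18 6-ethyl-4-hydroxy-3-({(2S)-4,6-dihydroxy-7-[(2S)-2-methylbutanoyl]-2-(prop-1-en-2-yl)-2,3-dihydro-1-benzofuran-5-yl}methyl)-5-methyl-2H-pyran-2-one (target), via ortho-quinone methide 17 (not isolated)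
Conditions: 16 (1.3 equiv), 1,4-dioxane, 90 °C, N2 sweep
Reagents that add atoms: none
Why: Proton transfer from the acidic pyranone to the benzylic amine gives an ammonium pyronate, the flanking C4/C6 phenol(ate) expels dimethylamine to form ortho-quinone methide 17, C3 of the pyronate adds to its exocyclic methylene (Michael addition), and tautomerisation restores both the phloroglucinol and the 4-hydroxy-2-pyranone rings. The closest known reaction type is the thermal coupling of phenolic Mannich bases with cyclic 1,3-dicarbonyl C-nucleophiles such as 4-hydroxycoumarins and 4-hydroxy-6-methyl-2-pyranone through ortho-quinone methides, the same logic as the presumed biosynthesis of methylene-bridged phloroglucinol–pyranones. No ring is closed and no stereocentre is formed; both existing stereocentres are remote from the reacting atoms and meet only a weak amine base. The step needs C- over O-alkylation of the pyranone and capture of the quinone methide before it oligomerises: C3 is the only unsubstituted nucleophilic carbon of 16 and any O-adduct can revert to the quinone methide, while 12 has no free ring carbon left, 16 is used in excess and dimethylamine is swept out so that the addition becomes irreversible.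

**Compound list**

1 | 2-methyl-2-vinyloxirane (racemic) | CC1(C=C)CO1 | starting material
2 | (2E)-4-chloro-2-methylbut-2-en-1-ol | OC/C(C)=C/CCl | intermediate
3 | (2E)-4-chloro-2-methylbut-2-en-1-yl methyl carbonate | COC(=O)OC/C(C)=C/CCl | intermediate
4 | (2S)-2-methylbutanoic acid | OC(=O)[C@@H](C)CC | starting material
5 | phloroglucinol | Oc1cc(O)cc(O)c1 | starting material
6 | (2S)-2-methylbutanoyl chloride (not isolated) | ClC(=O)[C@@H](C)CC | intermediate
7 | (2S)-2-methyl-1-(2,4,6-trihydroxyphenyl)butan-1-one | O=C([C@@H](C)CC)c1c(O)cc(O)cc1O | intermediate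
8 | methyl (2E)-2-methyl-4-{2,4,6-trihydroxy-3-[(2S)-2-methylbutanoyl]phenyl}but-2-en-1-yl carbonate | COC(=O)OC/C(C)=C/Cc1c(O)cc(O)c(C(=O)[C@@H](C)CC)c1O | intermediate
9 | methyl (2E)-4-{6-[(tert-butyldimethylsilyl)oxy]-2,4-dihydroxy-3-[(2S)-2-methylbutanoyl]phenyl}-2-methylbut-2-en-1-yl carbonate | COC(=O)OC/C(C)=C/Cc1c(O[Si](C)(C)C(C)(C)C)cc(O)c(C(=O)[C@@H](C)CC)c1O | intermediate
10 | (2S)-1-[(2S)-4-[(tert-butyldimethylsilyl)oxy]-6-hydroxy-2-(prop-1-en-2-yl)-2,3-dihydro-1-benzofuran-7-yl]-2-methylbutan-1-one (not isolated) | C=C(C)[C@@H]1Cc2c(O[Si](C)(C)C(C)(C)C)cc(O)c(C(=O)[C@@H](C)CC)c2O1 | intermediate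
11 | (2S)-1-[(2S)-4,6-dihydroxy-2-(prop-1-en-2-yl)-2,3-dihydro-1-benzofuran-7-yl]-2-methylbutan-1-one | C=C(C)[C@@H]1Cc2c(O)cc(O)c(C(=O)[C@@H](C)CC)c2O1 | intermediate
12 | (2S)-1-[(2S)-5-[(dimethylamino)methyl]-4,6-dihydroxy-2-(prop-1-en-2-yl)-2,3-dihydro-1-benzofuran-7-yl]-2-methylbutan-1-one | C=C(C)[C@@H]1Cc2c(O)c(CN(C)C)c(O)c(C(=O)[C@@H](C)CC)c2O1 | intermediate
13 | methyl 3-oxopentanoate | CCC(=O)CC(=O)OC | starting material
14 | N-methoxy-N-methylpropanamide | CCC(=O)N(C)OC | starting material
15 | methyl 4-methyl-3,5-dioxoheptanoate (configurationally labile at C4) | CCC(=O)C(C)C(=O)CC(=O)OC | intermediate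
16 | 6-ethyl-4-hydroxy-5-methyl-2H-pyran-2-one | CCc1oc(=O)cc(O)c1C | intermediate
17 | (2S)-6-hydroxy-5-methylidene-7-[(2S)-2-methylbutanoyl]-2-(prop-1-en-2-yl)-2,3-dihydro-1-benzofuran-4(5H)-one (ortho-quinone methide, not isolated; the 6-oxo tautomer leads to the same product) | C=C(C)[C@@H]1CC2=C(O1)C(C(=O)[C@@H](C)CC)=C(O)C(=C)C2=O | intermediate
18 | 6-ethyl-4-hydroxy-3-({(2S)-4,6-dihydroxy-7-[(2S)-2-methylbutanoyl]-2-(prop-1-en-2-yl)-2,3-dihydro-1-benzofuran-5-yl}methyl)-5-methyl-2H-pyran-2-one | C=C(C)[C@@H]1Cc2c(O)c(Cc3c(O)c(C)c(CC)oc3=O)c(O)c(C(=O)[C@@H](C)CC)c2O1 | target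

**Totals**

Total step count: 10
Longest linear sequence: 7 steps (steps 1, 2, 4, 5, 6, 7, 10)

**Steps most likely to fail**

1. Step 6. Enantioface discrimination at the π-allyl terminus may be insufficient if ring closure outruns face equilibration. Pd(0) may also re-ionise the allylic aryl ether of the product and erode its configuration. Premature loss of the silyl group would let the para oxygen close the ring instead. The fallback sets the furan stereocentre by reagent-controlled epoxidation and SN2 inversion; it sets out from 7 and comes back at 11. Compound 7 is C-prenylated (prenyl bromide, DBU, THF) to (2S)-2-methyl-1-[2,4,6-trihydroxy-3-(3-methylbut-2-en-1-yl)phenyl]butan-1-one F1. MOMCl/iPr2NEt caps the para OH and the unhindered ortho OH to give (2S)-1-[2-hydroxy-4,6-bis(methoxymethoxy)-3-(3-methylbut-2-en-1-yl)phenyl]-2-methylbutan-1-one F2, leaving free the chelated OH next to the prenyl group. Shi asymmetric epoxidation (fructose-derived ketone of the hand that gives the R epoxide, Oxone, pH 10.5, MeCN/DMM, 0 °C) should give (2S)-1-[3-{[(2R)-3,3-dimethyloxiran-2-yl]methyl}-2-hydroxy-4,6-bis(methoxymethoxy)phenyl]-2-methylbutan-1-one F3. K2CO3/MeOH lets the free phenoxide open the epoxide 5-exo at the secondary carbon with inversion to (2S)-1-[(2S)-2-(2-hydroxypropan-2-yl)-4,6-bis(methoxymethoxy)-2,3-dihydro-1-benzofuran-7-yl]-2-methylbutan-1-one F4. Burgess reagent (toluene, 50 °C) dehydrates the tertiary alcohol to (2S)-1-[(2S)-4,6-bis(methoxymethoxy)-2-(prop-1-en-2-yl)-2,3-dihydro-1-benzofuran-7-yl]-2-methylbutan-1-one F5. ZnBr2/n-PrSH (CH2Cl2, 0 °C) removes both MOM groups to give 11.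

2. Step 4. O-alkylation and a second C-alkylation at the other equivalent ring carbon may compete with the wanted mono-C-alkylation, and the phenoxide or the base may attack the carbonate. The fallback replaces the SN2 alkylation by a Pd-π-allyl electrophile; it sets out from 7 (with 1) and comes back at 9. Pd(PPh3)4-catalysed Tsuji–Trost allylation of 7 with vinyl epoxide 1 (THF, rt) should give mainly (2S)-1-{2,4,6-trihydroxy-3-[(2E)-4-hydroxy-3-methylbut-2-en-1-yl]phenyl}-2-methylbutan-1-one F6, because the alkoxide of the π-allyl complex deprotonates the phenol, attack occurs at the unsubstituted terminus, and O-allyl ethers re-ionise and funnel to carbon. TBSCl/Et3N without a nucleophilic catalyst silylates the phenoxide of the most acidic (para) OH and not the neutral primary alcohol, giving (2S)-1-{4-[(tert-butyldimethylsilyl)oxy]-2,6-dihydroxy-3-[(2E)-4-hydroxy-3-methylbut-2-en-1-yl]phenyl}-2-methylbutan-1-one F7. Methyl chloroformate/pyridine at −20 °C then acylates the primary allylic alcohol in preference to the two hydrogen-bonded, hindered phenols to give 9.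

3. Step 10. The quinone methide may be consumed by self-condensation, or by re-addition of dimethylamine and oxygen nucleophiles, faster than C3 of the pyranone adds. The fallback forms the same CH2–C3 link by condensation and reduction without a free quinone methide; it sets out from 11 and comes back at 18. Vilsmeier–Haack formylation of 11 (POCl3, DMF, MeCN, 0 °C; aq. NaOAc) at the only free ring carbon gives (2S)-4,6-dihydroxy-7-[(2S)-2-methylbutanoyl]-2-(prop-1-en-2-yl)-2,3-dihydro-1-benzofuran-5-carbaldehyde F8. A three-component reductive alkylation of F8 with 16 and Hantzsch ester (L-proline cat., EtOH/CH2Cl2, rt) should then give 18: Knoevenagel condensation at C3 of the pyranone is followed by in-flask transfer hydrogenation of the benzylidene intermediate.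

**Further compounds**

F1 | step 6 | (2S)-2-methyl-1-[2,4,6-trihydroxy-3-(3-methylbut-2-en-1-yl)phenyl]butan-1-one | CC(C)=CCc1c(O)cc(O)c(C(=O)[C@@H](C)CC)c1O
F2 | step 6 | (2S)-1-[2-hydroxy-4,6-bis(methoxymethoxy)-3-(3-methylbut-2-en-1-yl)phenyl]-2-methylbutan-1-one | CC(C)=CCc1c(OCOC)cc(OCOC)c(C(=O)[C@@H](C)CC)c1O
F3 | step 6 | (2S)-1-[3-{[(2R)-3,3-dimethyloxiran-2-yl]methyl}-2-hydroxy-4,6-bis(methoxymethoxy)phenyl]-2-methylbutan-1-one | COCOc1cc(OCOC)c(C[C@H]2OC2(C)C)c(O)c1C(=O)[C@@H](C)CC
F4 | step 6 | (2S)-1-[(2S)-2-(2-hydroxypropan-2-yl)-4,6-bis(methoxymethoxy)-2,3-dihydro-1-benzofuran-7-yl]-2-methylbutan-1-one | CC(C)(O)[C@@H]1Cc2c(OCOC)cc(OCOC)c(C(=O)[C@@H](C)CC)c2O1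
F5 | step 6 | (2S)-1-[(2S)-4,6-bis(methoxymethoxy)-2-(prop-1-en-2-yl)-2,3-dihydro-1-benzofuran-7-yl]-2-methylbutan-1-one | C=C(C)[C@@H]1Cc2c(OCOC)cc(OCOC)c(C(=O)[C@@H](C)CC)c2O1
F6 | step 4 | (2S)-1-{2,4,6-trihydroxy-3-[(2E)-4-hydroxy-3-methylbut-2-en-1-yl]phenyl}-2-methylbutan-1-one | OC/C(C)=C/Cc1c(O)cc(O)c(C(=O)[C@@H](C)CC)c1O
F7 | step 4 | (2S)-1-{4-[(tert-butyldimethylsilyl)oxy]-2,6-dihydroxy-3-[(2E)-4-hydroxy-3-methylbut-2-en-1-yl]phenyl}-2-methylbutan-1-one | OC/C(C)=C/Cc1c(O[Si](C)(C)C(C)(C)C)cc(O)c(C(=O)[C@@H](C)CC)c1O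
F8 | step 10 | (2S)-4,6-dihydroxy-7-[(2S)-2-methylbutanoyl]-2-(prop-1-en-2-yl)-2,3-dihydro-1-benzofuran-5-carbaldehyde | C=C(C)[C@@H]1Cc2c(O)c(C=O)c(O)c(C(=O)[C@@H](C)CC)c2O1
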